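Plan (target numbering: C1 = OMe bridgehead, C2 = CH–OAc, C3=C4 = enol ether, C5 = allyl bridgehead, C6 = CH–Me, C7 = CH–Ar, C8 = bridging C=O)
Retrosynthesis: the C2 acetate and the C8 ketone are adjusted last; the C1–C7 bond of the cyclopentanone ring C1–C8–C5–C6–C7 is traced back by a retro-α-ketol shift to a C2–C7 bond, giving a bridgehead-oxygenated bicyclo[2.2.2]oct-5-en-2-one, which is cut at C5–C6 and C2–C7 (retro-Diels–Alder) into a masked o-benzoquinone and (E)-isoelemicin.
Enabling feature: C1 carries oxygen and lies between the C8 carbonyl and the oxygenated C2, which is allylic to the C3=C4 enol ether; this vicinal C1(O)–C2(O) pair is an acyloin retron, and a 1,2-shift of C7 between C2 and C1 interconverts the cyclopentanone ring with a cyclohexane ring C2–C1–C8–C5–C6–C7 and ends in a conjugated enone.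
Forward order: tetra-oxygenated allylarene, dearomatisation to the cyclohexadienone, [4+2] cycloaddition to the bicyclo[2.2.2]octenone (all rings six-membered), contraction of one six-membered ring to the cyclopentane (bicyclo[3.2.1]octane), then oxidation-level adjustment at C2 and C8.
Stereochemistry: trans C6/C7 from the E-alkene and their orientation from endo-aryl cycloaddition; C7 migrates with retention and C1 is fixed by the bicycle; C2 is set by hydride attack from the face of the C8 bridge.
Absolute configuration: a (−)-menthyl carbonate on the dienyl oxygen makes the two cycloadducts diastereomers, which are separated; the auxiliary is shed in the key step.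

Key step: step 8

Assumption: the remote menthyl group is not relied on for face selectivity; the two cycloadducts of step 7 are taken to be separable, and the one drawn as 12 is to be identified crystallographically before it is carried on.

Step 1
Reactants: 1 5-bromo-1,2,3-trimethoxybenzene; 2 (E)-4,4,5,5-tetramethyl-2-(prop-1-en-1-yl)-1,3,2-dioxaborolane
Product: 3 (E)-1,2,3-trimethoxy-5-(prop-1-en-1-yl)benzene ((E)-isoelemicin)
Conditions: Pd(dppf)Cl2 (3 mol %), K2CO3, 1,4-dioxane–H2O, 85 °C
Reagents that add atoms: none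
Why: Suzuki–Miyaura coupling of an aryl bromide with a stereodefined alkenylboronate proceeds with retention of the E geometry and should give the dienophile free of the Z isomer.

Step 2
Reactants: 4 2,5-dimethoxyphenol
Product: 5 4-bromo-2,5-dimethoxyphenol
Conditions: NBS, MeCN, 0 °C
Reagents that add atoms: N-bromosuccinimide, O=C1CCC(=O)N1Br
Why: Electrophilic aromatic bromination is directed para to the free hydroxyl, a position that is also ortho to a methoxy group, so the halogen should land on the carbon that is to carry the allyl group.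

Step 3
Reactants: 5 4-bromo-2,5-dimethoxyphenol
Product: 6 2,5-dimethoxy-4-(prop-2-en-1-yl)phenol
Conditions: allylSnBu3, Pd(PPh3)4 (5 mol %), DMF, 90 °C
Reagents that add atoms: allyltributylstannane, C=CC[Sn](CCCC)(CCCC)CCCC
Why: Stille coupling of the aryl bromide with the allylstannane runs without base, so the free phenol is tolerated and the terminal alkene should not be isomerised into conjugation.

Step 4
Reactants: 6 2,5-dimethoxy-4-(prop-2-en-1-yl)phenol
Product: 7 2-hydroxy-3,6-dimethoxy-5-(prop-2-en-1-yl)benzaldehyde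
Conditions: MgCl2, Et3N, (CH2O)n, MeCN, reflux; then aqueous HCl
Reagents that add atoms: paraformaldehyde (as formaldehyde), C=O
Why: Magnesium-mediated ortho-formylation of a phenol delivers formaldehyde through the magnesium phenoxide to the only free ortho position, which fixes without ambiguity the site of the future second phenolic oxygen.

Step 5
Reactants: 7 2-hydroxy-3,6-dimethoxy-5-(prop-2-en-1-yl)benzaldehyde
Product: 8 2-formyl-3,6-dimethoxy-4-(prop-2-en-1-yl)phenyl (1R,2S,5R)-5-methyl-2-(propan-2-yl)cyclohexyl carbonate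
Conditions: (−)-menthyl chloroformate, Et3N, DMAP (10 mol %), CH2Cl2, 0 °C to rt
Reagents that add atoms: (1R,2S,5R)-(−)-menthyl chloroformate, ClC(=O)O[C@@H]1C[C@H](C)CC[C@H]1C(C)C
Why: DMAP-catalysed carbonate formation at the only hydroxyl places the chiral, base-labile group on the oxygen that is to become the bridgehead alkoxide, with no regiochemical alternative.

Step 6
Reactants: 8 2-formyl-3,6-dimethoxy-4-(prop-2-en-1-yl)phenyl (1R,2S,5R)-menthyl carbonate
Product: 10 2-hydroxy-3,6-dimethoxy-4-(prop-2-en-1-yl)phenyl (1R,2S,5R)-5-methyl-2-(propan-2-yl)cyclohexyl carbonate, via aryl formate 9 (not isolated)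
Conditions: mCPBA, CH2Cl2, 0 °C to rt; then MeOH, TsOH (catalytic), 0 °C
Reagents that add atoms: 3-chloroperoxybenzoic acid, OOC(=O)c1cccc(Cl)c1
Why: Dakin-type Baeyer–Villiger oxidation of the electron-rich ortho-alkoxybenzaldehyde should proceed by aryl migration faster than epoxidation of the monosubstituted alkene, and acid-catalysed methanolysis of the labile formate frees the phenol without the basic conditions under which the neighbouring carbonate could migrate or cyclise.

Step 7
Reactants: 10 2-hydroxy-3,6-dimethoxy-4-(prop-2-en-1-yl)phenyl (1R,2S,5R)-menthyl carbonate; 3 (E)-isoelemicin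
Product: 12 (1R,2S,5R)-5-methyl-2-(propan-2-yl)cyclohexyl (1S,4S,7R,8S)-3,3,6-trimethoxy-8-methyl-2-oxo-4-(prop-2-en-1-yl)-7-(3,4,5-trimethoxyphenyl)bicyclo[2.2.2]oct-5-en-1-yl carbonate, via masked o-benzoquinone 11 (not isolated)
Conditions: PhI(OAc)2, MeOH, 0 °C; solvent exchange; 3 (3 equiv), toluene, 105 °C, sealed tube; chromatographic separation of the two cycloadducts
Reagents that add atoms: methanol, CO
Why: Oxidative dearomatisation adds methanol at the methoxy-bearing ortho carbon to give the o-quinone monoketal, whose inverse-electron-demand Diels–Alder reaction with the styrene-type alkene should follow the ortho and endo preferences known for such dienones (CHMe carbon to the δ-carbon C4 of 12, aryl-bearing carbon to the α-carbon C1, aryl under the diene), so that the E geometry gives trans C7/C8 with the aryl group syn to the enol ether bridge, while attack on the two diene faces gives carbonate diastereomers from which 12 is separated.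

Step 8
Reactants: 12 (1R,2S,5R)-menthyl (1S,4S,7R,8S)-3,3,6-trimethoxy-8-methyl-2-oxo-4-(prop-2-en-1-yl)-7-(3,4,5-trimethoxyphenyl)bicyclo[2.2.2]oct-5-en-1-yl carbonate
Product: 14 (1S,5S,6S,7R)-1-hydroxy-3,8,8-trimethoxy-6-methyl-5-(prop-2-en-1-yl)-7-(3,4,5-trimethoxyphenyl)bicyclo[3.2.1]oct-3-en-2-one, via bridgehead ketol 13 (not isolated)
Conditions: K2CO3 (0.5 equiv), MeOH, 0 °C to rt
Reagents that add atoms: none
Why: Methoxide attacks the carbonate carbonyl and expels the better leaving group, the α-keto bridgehead alkoxide of 13; as its C1–O− becomes C=O the aryl-bearing carbon C7 shifts suprafacially from C1 to the adjacent carbonyl carbon C2 (α-ketol or acyloin rearrangement), and the new tertiary alkoxide is protonated by methanol, so the base is catalytic. The closest known reaction type is the base-mediated α-ketol rearrangement of bridgehead-hydroxy bicyclo[2.2.2]octan-2-ones to 1-hydroxybicyclo[3.2.1]octan-2-ones. No ring is closed end to end: the six-membered ring C1–C2–C3–C4–C8–C7 of 12 loses C1 through the 1,2-shift (a three-centre migration onto the carbonyl carbon) and becomes the cyclopentane C2–C3–C4–C8–C7, while the ring that holds the enol ether keeps its size and the third ring grows to seven members. The only new stereocenter, the carbinol carbon (C1 of 14), is a bridgehead whose configuration is dictated by the bicycle, C7 migrates with retention, and C4 and C8 of 12 are untouched. The selectivity needed is migration of C7 and not of the vinylic carbon C6, both bonds being equally aligned with the carbonyl π* orbital; the rearrangement is reversible and only the C7 shift ends in a conjugated 3-methoxy-enone with the alkene in the three-carbon bridge, whereas the vinyl shift would give an unconjugated ketone in a more strained bicyclo[3.2.1]oct-6-ene, so equilibration should funnel the material to 14.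

Step 9
Reactants: 14 (1S,5S,6S,7R)-1-hydroxy-3,8,8-trimethoxy-6-methyl-5-(prop-2-en-1-yl)-7-(3,4,5-trimethoxyphenyl)bicyclo[3.2.1]oct-3-en-2-one
Product: 15 (1S,5S,6S,7R)-1,3,8,8-tetramethoxy-6-methyl-5-(prop-2-en-1-yl)-7-(3,4,5-trimethoxyphenyl)bicyclo[3.2.1]oct-3-en-2-one
Conditions: NaH, MeI, THF–DMF, 0 °C to rt
Reagents that add atoms: iodomethane, CI
Why: Williamson O-methylation of the tertiary alkoxide should be clean because the ketone has no enolisable α-hydrogen and the alkoxide of 14 is the thermodynamic terminus of the ketol manifold, so exposure to base does not scramble the skeleton.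

Step 10
Reactants: 15 (1S,5S,6S,7R)-1,3,8,8-tetramethoxy-6-methyl-5-(prop-2-en-1-yl)-7-(3,4,5-trimethoxyphenyl)bicyclo[3.2.1]oct-3-en-2-one
Product: 16 (1R,5S,6S,7R)-1,3-dimethoxy-6-methyl-5-(prop-2-en-1-yl)-7-(3,4,5-trimethoxyphenyl)bicyclo[3.2.1]oct-3-ene-2,8-dione
Conditions: 2 M HCl, THF, 45 °C
Reagents that add atoms: water, O
Why: Acid-catalysed ketal hydrolysis unmasks the bridging ketone at the one stage where the enol ether is protected by conjugation, since protonation of the 3-methoxy-enone at C4 would place a cation at C3 next to the C2 carbonyl and is disfavoured.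

Step 11
Reactants: 16 (1R,5S,6S,7R)-1,3-dimethoxy-6-methyl-5-(prop-2-en-1-yl)-7-(3,4,5-trimethoxyphenyl)bicyclo[3.2.1]oct-3-ene-2,8-dione
Product: 17 (1R,2R,5S,6S,7R,8S)-1,3-dimethoxy-6-methyl-5-(prop-2-en-1-yl)-7-(3,4,5-trimethoxyphenyl)bicyclo[3.2.1]oct-3-ene-2,8-diol
Conditions: NaBH4 (excess), CeCl3·7H2O, MeOH, −40 to 0 °C
Reagents that add atoms: none
Why: Luche reduction takes both carbonyls in 1,2-fashion, and at C2 hydride should enter from the face of the one-carbon bridge because the opposite face is screened by the endo aryl group at C7, which sets the (2R) carbinol with its hydroxyl syn to the aryl-bearing bridge, while the configuration formed at C8 (expected as drawn, by attack over the unsaturated bridge away from the exo methyl group) is erased in step 13.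

Step 12
Reactants: 17 (1R,2R,5S,6S,7R,8S)-1,3-dimethoxy-6-methyl-5-(prop-2-en-1-yl)-7-(3,4,5-trimethoxyphenyl)bicyclo[3.2.1]oct-3-ene-2,8-diol
Product: 18 (1R,2R,5S,6S,7R,8S)-8-hydroxy-1,3-dimethoxy-6-methyl-5-(prop-2-en-1-yl)-7-(3,4,5-trimethoxyphenyl)bicyclo[3.2.1]oct-3-en-2-yl acetate
Conditions: Ac2O (1.1 equiv), pyridine, DMAP (5 mol %), CH2Cl2, 0 °C
Reagents that add atoms: acetic anhydride, CC(=O)OC(C)=O
Why: DMAP-catalysed acetylation should distinguish the allylic C2 hydroxyl from the C8 hydroxyl, which sits between two quaternary bridgeheads and beside the exo methyl group, so that one equivalent of anhydride gives the monoacetate.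

Step 13
Reactants: 18 (1R,2R,5S,6S,7R,8S)-8-hydroxy-1,3-dimethoxy-6-methyl-5-(prop-2-en-1-yl)-7-(3,4,5-trimethoxyphenyl)bicyclo[3.2.1]oct-3-en-2-yl acetate
Product: 19 (1S,2R,5S,6S,7R)-1,3-dimethoxy-6-methyl-8-oxo-5-(prop-2-en-1-yl)-7-(3,4,5-trimethoxyphenyl)bicyclo[3.2.1]oct-3-en-2-yl acetate (CNP0181407.1)
Conditions: Dess–Martin periodinane, pyridine, CH2Cl2, rt
Reagents that add atoms: none
Why: Dess–Martin oxidation of the remaining secondary alcohol under pyridine buffering regenerates the bridging ketone without touching the enol ether, the allylic acetate or the terminal alkene, and no stereocenter is affected.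

Compound list
1 | 5-bromo-1,2,3-trimethoxybenzene | COc1cc(Br)cc(OC)c1OC | starting material
2 | (E)-4,4,5,5-tetramethyl-2-(prop-1-en-1-yl)-1,3,2-dioxaborolane | C/C=C/B1OC(C)(C)C(C)(C)O1 | starting material
3 | (E)-1,2,3-trimethoxy-5-(prop-1-en-1-yl)benzene | C/C=C/c1cc(OC)c(OC)c(OC)c1 | intermediate
4 | 2,5-dimethoxyphenol | Oc1cc(OC)ccc1OC | starting material
5 | 4-bromo-2,5-dimethoxyphenol | Oc1cc(OC)c(Br)cc1OC | intermediate
6 | 2,5-dimethoxy-4-(prop-2-en-1-yl)phenol | Oc1cc(OC)c(CC=C)cc1OC | intermediate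
7 | 2-hydroxy-3,6-dimethoxy-5-(prop-2-en-1-yl)benzaldehyde | O=Cc1c(O)c(OC)cc(CC=C)c1OC | intermediate
8 | 2-formyl-3,6-dimethoxy-4-(prop-2-en-1-yl)phenyl (1R,2S,5R)-5-methyl-2-(propan-2-yl)cyclohexyl carbonate | O=Cc1c(OC(=O)O[C@@H]2C[C@H](C)CC[C@H]2C(C)C)c(OC)cc(CC=C)c1OC | intermediate
9 | 2-(formyloxy)-3,6-dimethoxy-4-(prop-2-en-1-yl)phenyl (1R,2S,5R)-5-methyl-2-(propan-2-yl)cyclohexyl carbonate | O=COc1c(OC(=O)O[C@@H]2C[C@H](C)CC[C@H]2C(C)C)c(OC)cc(CC=C)c1OC | intermediate
10 | 2-hydroxy-3,6-dimethoxy-4-(prop-2-en-1-yl)phenyl (1R,2S,5R)-5-methyl-2-(propan-2-yl)cyclohexyl carbonate | Oc1c(OC(=O)O[C@@H]2C[C@H](C)CC[C@H]2C(C)C)c(OC)cc(CC=C)c1OC | intermediate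
11 | 2,5,5-trimethoxy-6-oxo-4-(prop-2-en-1-yl)cyclohexa-1,3-dien-1-yl (1R,2S,5R)-5-methyl-2-(propan-2-yl)cyclohexyl carbonate | O=C1C(OC(=O)O[C@@H]2C[C@H](C)CC[C@H]2C(C)C)=C(OC)C=C(CC=C)C1(OC)OC | intermediate
12 | (1R,2S,5R)-5-methyl-2-(propan-2-yl)cyclohexyl (1S,4S,7R,8S)-3,3,6-trimethoxy-8-methyl-2-oxo-4-(prop-2-en-1-yl)-7-(3,4,5-trimethoxyphenyl)bicyclo[2.2.2]oct-5-en-1-yl carbonate | C=CC[C@]12C=C(OC)[C@](OC(=O)O[C@@H]3C[C@H](C)CC[C@H]3C(C)C)(C(=O)C1(OC)OC)[C@@H](c1cc(OC)c(OC)c(OC)c1)[C@@H]2C | intermediate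
13 | (1S,4S,7R,8S)-1-hydroxy-3,3,6-trimethoxy-8-methyl-4-(prop-2-en-1-yl)-7-(3,4,5-trimethoxyphenyl)bicyclo[2.2.2]oct-5-en-2-one (present as its alkoxide) | C=CC[C@]12C=C(OC)[C@](O)(C(=O)C1(OC)OC)[C@@H](c1cc(OC)c(OC)c(OC)c1)[C@@H]2C | intermediate
14 | (1S,5S,6S,7R)-1-hydroxy-3,8,8-trimethoxy-6-methyl-5-(prop-2-en-1-yl)-7-(3,4,5-trimethoxyphenyl)bicyclo[3.2.1]oct-3-en-2-one | C=CC[C@]12C=C(OC)C(=O)[C@](O)(C1(OC)OC)[C@@H](c1cc(OC)c(OC)c(OC)c1)[C@@H]2C | intermediate
15 | (1S,5S,6S,7R)-1,3,8,8-tetramethoxy-6-methyl-5-(prop-2-en-1-yl)-7-(3,4,5-trimethoxyphenyl)bicyclo[3.2.1]oct-3-en-2-one | C=CC[C@]12C=C(OC)C(=O)[C@](OC)(C1(OC)OC)[C@@H](c1cc(OC)c(OC)c(OC)c1)[C@@H]2C | intermediate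
16 | (1R,5S,6S,7R)-1,3-dimethoxy-6-methyl-5-(prop-2-en-1-yl)-7-(3,4,5-trimethoxyphenyl)bicyclo[3.2.1]oct-3-ene-2,8-dione | C=CC[C@]12C=C(OC)C(=O)[C@](OC)(C1=O)[C@@H](c1cc(OC)c(OC)c(OC)c1)[C@@H]2C | intermediate
17 | (1R,2R,5S,6S,7R,8S)-1,3-dimethoxy-6-methyl-5-(prop-2-en-1-yl)-7-(3,4,5-trimethoxyphenyl)bicyclo[3.2.1]oct-3-ene-2,8-diol | C=CC[C@]12C=C(OC)[C@@H](O)[C@](OC)([C@H]1O)[C@@H](c1cc(OC)c(OC)c(OC)c1)[C@@H]2C | intermediate
18 | (1R,2R,5S,6S,7R,8S)-8-hydroxy-1,3-dimethoxy-6-methyl-5-(prop-2-en-1-yl)-7-(3,4,5-trimethoxyphenyl)bicyclo[3.2.1]oct-3-en-2-yl acetate | C=CC[C@]12C=C(OC)[C@@H](OC(C)=O)[C@](OC)([C@H]1O)[C@@H](c1cc(OC)c(OC)c(OC)c1)[C@@H]2C | intermediate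
19 | (1S,2R,5S,6S,7R)-1,3-dimethoxy-6-methyl-8-oxo-5-(prop-2-en-1-yl)-7-(3,4,5-trimethoxyphenyl)bicyclo[3.2.1]oct-3-en-2-yl acetate | C=CC[C@]12C=C(OC)[C@@H](OC(C)=O)[C@](OC)(C1=O)[C@@H](c1cc(OC)c(OC)c(OC)c1)[C@@H]2C | target

Total step count: 13. Longest linear sequence: 12 steps (steps 2 to 13, from 4 to 19).

Steps most likely to fail

Step 7. What may go wrong: slow cycloaddition between a diene with two fully substituted termini and a 1,2-disubstituted alkene, competing exo-aryl approach, and no facial bias from the remote auxiliary combined with co-elution of the two face-diastereomers. Fallback: the bicyclo[3.2.1] core is assembled directly instead of through the bicyclo[2.2.2] adduct. It sets out from 3 and commercial 2,3,4-trimethoxyphenol F1 and comes back at 16. The phenol is O-allylated (allyl bromide, K2CO3, acetone) to 1-(allyloxy)-2,3,4-trimethoxybenzene F2, and Claisen rearrangement (N,N-diethylaniline, 190 °C) gives 6-allyl-2,3,4-trimethoxyphenol F3. Oxidation with PhI(OAc)2 in methanol, which for a para-methoxyphenol gives the p-quinone monoketal, leads to 2-allyl-4,4,5,6-tetramethoxycyclohexa-2,5-dien-1-one F4. Ionisation of the ketal with SnCl4 or TMSOTf in CH2Cl2 at −78 °C in the presence of 3 triggers the classical quinone-monoketal [5+2] cycloaddition, and aqueous work-up hydrolyses the resulting oxocarbenium ion to the dione as a racemate. The racemate is resolved by preparative chromatography on a chiral stationary phase into 16 and its enantiomer, (1S,5R,6R,7S)-dione F5.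

Step 10. What may go wrong: incomplete hydrolysis of the hindered, inductively deactivated bridging ketal, or concurrent cleavage of the 3-methoxy enol ether under the acid that is needed. Fallback: the enol ether is not preserved but restored. It sets out from 15 and comes back at 16. Forcing hydrolysis (6 M HCl, dioxane, 60 °C) is allowed to cleave both the ketal and the enol ether, giving the diosphenol (1R,5S,6S,7R)-3-hydroxy-1-methoxy-6-methyl-5-(prop-2-en-1-yl)-7-(3,4,5-trimethoxyphenyl)bicyclo[3.2.1]oct-3-ene-2,8-dione F6. The diketone can enolise only toward C4, so O-methylation of its acidic enol with trimethylsilyldiazomethane in methanol–toluene should give 16.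

Step 12. What may go wrong: insufficient discrimination between two hindered secondary hydroxyls, leading to acetylation at C8 or at both positions. Fallback: the two oxygens are differentiated at the ketone stage instead. It sets out from 16 and comes back at 19, bypassing 17 and 18. Reduction with LiAlH(OtBu)3 in THF at −78 °C is aimed at the enone carbonyl alone; the bulky hydride should be kept from the bridging carbonyl, which is flanked by two quaternary carbons and shielded by the exo methyl group. This gives (1S,2R,5S,6S,7R)-2-hydroxy-1,3-dimethoxy-6-methyl-5-(prop-2-en-1-yl)-7-(3,4,5-trimethoxyphenyl)bicyclo[3.2.1]oct-3-en-8-one F7, which has a single hydroxyl and is acetylated (Ac2O, pyridine, DMAP) to 19.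

Further compounds
F1 | step 7 | 2,3,4-trimethoxyphenol | COc1ccc(O)c(OC)c1OC
F2 | step 7 | 1-(allyloxy)-2,3,4-trimethoxybenzene | C=CCOc1ccc(OC)c(OC)c1OC
F3 | step 7 | 6-allyl-2,3,4-trimethoxyphenol | C=CCc1cc(OC)c(OC)c(OC)c1O
F4 | step 7 | 2-allyl-4,4,5,6-tetramethoxycyclohexa-2,5-dien-1-one | C=CCC1=CC(OC)(OC)C(OC)=C(OC)C1=O
F5 | step 7 | (1S,5R,6R,7S)-1,3-dimethoxy-6-methyl-5-(prop-2-en-1-yl)-7-(3,4,5-trimethoxyphenyl)bicyclo[3.2.1]oct-3-ene-2,8-dione | C=CC[C@@]12C=C(OC)C(=O)[C@@](OC)(C1=O)[C@H](c1cc(OC)c(OC)c(OC)c1)[C@H]2C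
F6 | step 10 | (1R,5S,6S,7R)-3-hydroxy-1-methoxy-6-methyl-5-(prop-2-en-1-yl)-7-(3,4,5-trimethoxyphenyl)bicyclo[3.2.1]oct-3-ene-2,8-dione | C=CC[C@]12C=C(O)C(=O)[C@](OC)(C1=O)[C@@H](c1cc(OC)c(OC)c(OC)c1)[C@@H]2C
F7 | step 12 | (1S,2R,5S,6S,7R)-2-hydroxy-1,3-dimethoxy-6-methyl-5-(prop-2-en-1-yl)-7-(3,4,5-trimethoxyphenyl)bicyclo[3.2.1]oct-3-en-8-one | C=CC[C@]12C=C(OC)[C@@H](O)[C@](OC)(C1=O)[C@@H](c1cc(OC)c(OC)c(OC)c1)[C@@H]2C
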